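**Strategy.** The target is (2S)-7,4'-dihydroxyflavan-(4β→8)-(−)-epiafzelechin. Its upper C4 is a methine held by two oxygen-activated aryl carbons: C4a of the upper ring A (para to O7, ortho to O1) and C8 of the epiafzelechin ring A. C4 is therefore traced back to an aldehyde carbon. In one acid-catalysed operation the (S)-3-aryloxy-3-arylpropanal 6 closes the pyran ring C through the C4–C4a bond (Friedel–Crafts hydroxyalkylation), and the flavan-4-yl cation that follows is captured by C8 of tri-O-benzylepiafzelechin 8, trans to the C2 aryl group. C2 comes from a catalytic allylboration and a Mitsunobu inversion; the lower stereocentres are bought.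

Key step: step 5

Assumption: (−)-epiafzelechin (7) is taken as a catalogue natural product, and its two stereocentres are carried through unchanged.

**Step 1**
Reactants: 1 4-formylphenyl acetate; 2 allylboronic acid pinacol ester
Product: 3 4-[(1R)-1-hydroxybut-3-en-1-yl]phenyl acetate
Conditions: (R)-TRIP [(R)-3,3'-bis(2,4,6-triisopropylphenyl)-1,1'-binaphthyl-2,2'-diyl hydrogen phosphate] (5 mol %), toluene, −30 °C
Reagents that add atoms: none
Why: Chiral phosphoric acid-catalysed asymmetric allylboration (Brønsted acid activation of the boronate oxygen, closed chair-like six-membered transition state) should give the (R)-homoallylic alcohol with (R)-TRIP while the aryl acetate is untouched, the new stereocentre (the later C2) being set by the catalyst.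

**Step 2**
Reactants: 3 4-[(1R)-1-hydroxybut-3-en-1-yl]phenyl acetate; 4 3-(benzyloxy)phenol
Product: 5 4-[(1S)-1-[3-(benzyloxy)phenoxy]but-3-en-1-yl]phenyl acetate
Conditions: PPh3 (1.3 equiv), DIAD (1.3 equiv), toluene, 0 °C → rt
Reagents that add atoms: none
Why: Mitsunobu etherification, in which the phenol displaces the oxyphosphonium group by SN2 with inversion to give the (S)-ether, and the electron-poor 4-acetoxyphenyl group disfavours the benzylic ionisation that would erode the configuration.

**Step 3**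
Reactants: 5 4-[(1S)-1-[3-(benzyloxy)phenoxy]but-3-en-1-yl]phenyl acetate
Product: 6 4-[(1S)-1-[3-(benzyloxy)phenoxy]-3-oxopropyl]phenyl acetate
Conditions: OsO4 (2 mol %), NaIO4 (4 equiv), 2,6-lutidine (2 equiv), dioxane/H2O 3:1, rt; crude aldehyde used at once
Reagents that add atoms: NaIO4 (sodium periodate), [Na+].[O-]I(=O)(=O)=O; osmium tetroxide (catalytic oxygen carrier), O=[Os](=O)(=O)=O
Why: Lemieux–Johnson oxidation, in which catalytic dihydroxylation of the terminal alkene and periodate cleavage of the diol give the aldehyde under buffered conditions that touch neither the stereocentre nor the benzyl ether and acetate.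

**Step 4**
Reactants: 7 (−)-epiafzelechin [(2R,3R)-2-(4-hydroxyphenyl)chroman-3,5,7-triol]
Product: 8 (2R,3R)-5,7-bis(benzyloxy)-2-[4-(benzyloxy)phenyl]chroman-3-ol
Conditions: BnBr (3.3 equiv), K2CO3 (3.5 equiv), DMF, 0 °C → rt, argon
Reagents that add atoms: benzyl bromide, BrCc1ccccc1
Why: Williamson ether synthesis, in which the three phenols are deprotonated by the carbonate base and benzylated while the less acidic secondary 3-hydroxyl stays free, and no stereocentre is involved.

**Step 5**
Reactants: 6 4-[(1S)-1-[3-(benzyloxy)phenoxy]-3-oxopropyl]phenyl acetate; 8 (2R,3R)-5,7-bis(benzyloxy)-2-[4-(benzyloxy)phenyl]chroman-3-ol (2.5 equiv, excess recovered)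
Product: 11 4-[(2S,4R)-7-(benzyloxy)-4-[(2R,3R)-5,7-bis(benzyloxy)-2-[4-(benzyloxy)phenyl]-3-hydroxychroman-8-yl]chroman-2-yl]phenyl acetate, via flavan-4-ol 9 (not isolated), via flavan-4-yl cation 10 (not isolated)
Conditions: HNTf2 (10 mol %), CH2Cl2, −60 → −20 °C, slow addition of 6 to 8 and the acid; NaHCO3 quench
Reagents that add atoms: none
Why: The acid activates the aldehyde of 6, and the ring-A carbon that is ortho to the ether oxygen and para to the benzyloxy group attacks it in an intramolecular Friedel–Crafts hydroxyalkylation that forms the C4–C4a bond and closes ring C to flavan-4-ol 9; 9 ionises at once, with loss of water, to the flavan-4-yl cation 10 (stabilised by O1 and by the para benzyloxy group), which C8 of 8 captures in a second, intermolecular Friedel–Crafts alkylation that forms the interflavan bond. The closest known reaction types are the acid-catalysed double arylation of an aldehyde by two electron-rich arenes and the condensation of flavan-4-ols with phloroglucinol-type arenes in proanthocyanidin and 4-arylflavan chemistry. Ring C closes in a 6-exo-trig mode with respect to the carbonyl group (the arene π-bond is endocyclic), and this six-membered closure should outrun any intermolecular attack of 8 on the aldehyde. The new C4 stereocentre is controlled by C2: in the sofa-shaped cation the 2-aryl group sits equatorial, and the arene adds along the axial trajectory on the face that leads directly to the half-chair, which places the new aryl group pseudoaxial and trans to the 2-aryl group, that is (2S,4R). The step needs attack through C8 and not C6 of 8, which the tri-O-benzyl pattern secures as in the 4→8-selective couplings of benzylated flavan-3-ols; it needs closure para and not ortho to the benzyloxy group, which the crowding between the two ring oxygens secures; and it needs an intact C2–O1 bond, which the electron-poor 4-acetoxyphenyl group secures by disfavouring a benzylic cation at C2, while the excess of 8 suppresses capture of 10 by 9 or by the product.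

**Step 6**
Reactants: 11 4-[(2S,4R)-7-(benzyloxy)-4-[(2R,3R)-5,7-bis(benzyloxy)-2-[4-(benzyloxy)phenyl]-3-hydroxychroman-8-yl]chroman-2-yl]phenyl acetate
Product: 12 (2R,3R)-5,7-bis(benzyloxy)-8-[(2S,4R)-7-(benzyloxy)-2-(4-hydroxyphenyl)chroman-4-yl]-2-[4-(benzyloxy)phenyl]chroman-3-ol
Conditions: K2CO3 (0.3 equiv), MeOH/THF 1:1, 0 °C → rt, argon
Reagents that add atoms: none
Why: Base-catalysed methanolysis (transesterification) of the aryl acetate is much faster than any reaction of the benzyl ethers or of the flavan rings, so all four stereocentres are untouched.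

**Step 7**
Reactants: 12 (2R,3R)-5,7-bis(benzyloxy)-8-[(2S,4R)-7-(benzyloxy)-2-(4-hydroxyphenyl)chroman-4-yl]-2-[4-(benzyloxy)phenyl]chroman-3-ol
Product: 13 (2R,3R)-8-[(2S,4R)-7-hydroxy-2-(4-hydroxyphenyl)chroman-4-yl]-2-(4-hydroxyphenyl)chroman-3,5,7-triol (CNP0254623.2)
Conditions: H2 (1 atm), Pd(OH)2/C, THF/MeOH 1:1, rt; filtration, Sephadex LH-20
Reagents that add atoms: none
Why: Catalytic hydrogenolysis cleaves the four aryl benzyl ethers, whereas the cyclic benzylic C2–O1 bonds and the interflavan bond are known to survive these conditions in proanthocyanidin chemistry, so the stereocentres are untouched.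

**Compound list**

1 | 4-formylphenyl acetate | CC(=O)Oc1ccc(C=O)cc1 | starting material
2 | allylboronic acid pinacol ester | C=CCB1OC(C)(C)C(C)(C)O1 | starting material
3 | 4-[(1R)-1-hydroxybut-3-en-1-yl]phenyl acetate | C=CC[C@@H](O)c1ccc(OC(C)=O)cc1 | intermediate
4 | 3-(benzyloxy)phenol | Oc1cccc(OCc2ccccc2)c1 | starting material
5 | 4-[(1S)-1-[3-(benzyloxy)phenoxy]but-3-en-1-yl]phenyl acetate | C=CC[C@H](Oc1cccc(OCc2ccccc2)c1)c1ccc(OC(C)=O)cc1 | intermediate
6 | 4-[(1S)-1-[3-(benzyloxy)phenoxy]-3-oxopropyl]phenyl acetate | O=CC[C@H](Oc1cccc(OCc2ccccc2)c1)c1ccc(OC(C)=O)cc1 | intermediate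
7 | (−)-epiafzelechin, (2R,3R)-2-(4-hydroxyphenyl)chroman-3,5,7-triol | O[C@@H]1Cc2c(O)cc(O)cc2O[C@@H]1c1ccc(O)cc1 | starting material
8 | (2R,3R)-5,7-bis(benzyloxy)-2-[4-(benzyloxy)phenyl]chroman-3-ol | O[C@@H]1Cc2c(OCc3ccccc3)cc(OCc3ccccc3)cc2O[C@@H]1c1ccc(OCc2ccccc2)cc1 | intermediate
9 | 4-[(2S)-7-(benzyloxy)-4-hydroxychroman-2-yl]phenyl acetate (flavan-4-ol, C4 epimers, not isolated) | CC(=O)Oc1ccc([C@@H]2CC(O)c3ccc(OCc4ccccc4)cc3O2)cc1 | intermediate
10 | (2S)-2-(4-acetoxyphenyl)-7-(benzyloxy)chroman-4-ylium bis(trifluoromethanesulfonyl)amide (flavan-4-yl cation, not isolated) | CC(=O)Oc1ccc([C@@H]2C[CH+]c3ccc(OCc4ccccc4)cc3O2)cc1.O=S(=O)([N-]S(=O)(=O)C(F)(F)F)C(F)(F)F | intermediate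
11 | 4-[(2S,4R)-7-(benzyloxy)-4-[(2R,3R)-5,7-bis(benzyloxy)-2-[4-(benzyloxy)phenyl]-3-hydroxychroman-8-yl]chroman-2-yl]phenyl acetate | CC(=O)Oc1ccc([C@@H]2C[C@@H](c3c(OCc5ccccc5)cc(OCc5ccccc5)c4c3O[C@H](c3ccc(OCc5ccccc5)cc3)[C@H](O)C4)c3ccc(OCc5ccccc5)cc3O2)cc1 | intermediate
12 | (2R,3R)-5,7-bis(benzyloxy)-8-[(2S,4R)-7-(benzyloxy)-2-(4-hydroxyphenyl)chroman-4-yl]-2-[4-(benzyloxy)phenyl]chroman-3-ol | Oc1ccc([C@@H]2C[C@@H](c3c(OCc5ccccc5)cc(OCc5ccccc5)c4c3O[C@H](c3ccc(OCc5ccccc5)cc3)[C@H](O)C4)c3ccc(OCc5ccccc5)cc3O2)cc1 | intermediate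
13 | (2R,3R)-8-[(2S,4R)-7-hydroxy-2-(4-hydroxyphenyl)chroman-4-yl]-2-(4-hydroxyphenyl)chroman-3,5,7-triol | Oc1ccc([C@@H]2C[C@@H](c3c(O)cc(O)c4c3O[C@H](c3ccc(O)cc3)[C@H](O)C4)c3ccc(O)cc3O2)cc1 | target

**Step count.** Total: 7 steps. Longest linear sequence: 6 steps (1, 2, 3, 5, 6, 7).

**Steps most likely to fail**

1. Step 5. The cation may be captured with insufficient facial or positional selectivity, the flavan-4-ol and its cation may self-condense, or the aryloxide may be lost from the aldehyde by β-elimination before ring closure. The fallback separates the two events and sets out from 6. Pinnick oxidation (NaClO2, NaH2PO4, 2-methyl-2-butene, t-BuOH/H2O) should give (3S)-3-(4-acetoxyphenyl)-3-[3-(benzyloxy)phenoxy]propanoic acid F1. Intramolecular Friedel–Crafts acylation through the mixed anhydride (trifluoroacetic anhydride, CH2Cl2, 0 °C → rt) should close ring C through the same C4–C4a bond, at an oxidation level where no C4 cation can form, to give the (2S)-flavanone 4-[(2S)-7-(benzyloxy)-4-oxochroman-2-yl]phenyl acetate F2. Reduction (NaBH4, CeCl3·7H2O, MeOH/THF, −40 °C) should give the flavan-4-ol 9, now isolated as its 2,4-cis isomer. This is coupled with 8 (TMSOTf, CH2Cl2, −78 °C) through cation 10, where axial attack should be most selective, and the route is rejoined at 11.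

2. Step 3. The β-aryloxy aldehyde may lose the aryloxide by retro-oxa-Michael elimination during cleavage, work-up or concentration. The fallback sets out from 5 and never isolates the aldehyde. Ozonolysis in CH2Cl2/MeOH at −78 °C, reduction with Me2S and treatment of the solution with HC(OMe)3 and PPTS should give the dimethyl acetal 4-[(1S)-1-[3-(benzyloxy)phenoxy]-3,3-dimethoxypropyl]phenyl acetate F3. With 8 and TMSOTf (CH2Cl2, −78 → −30 °C), F3 should ionise to an oxocarbenium ion that closes ring C to the 4-methoxyflavan 4-[(2S)-7-(benzyloxy)-4-methoxychroman-2-yl]phenyl acetate F4. F4 ionises to the same cation 10, and the route is rejoined at 11.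

3. Step 4. Competing C-benzylation of the phloroglucinol ring, O-benzylation of the 3-hydroxyl and base-induced opening of ring C with epimerisation at C2 may consume the bought flavan-3-ol. The fallback sets out from 7 and uses it unprotected as the nucleophile in the cascade with 6 (catalytic HNTf2, 1,1,1,3,3,3-hexafluoro-2-propanol/CH2Cl2, 0 °C). This should give the coupled product 4-[(2S,4R)-7-(benzyloxy)-4-[(2R,3R)-3,5,7-trihydroxy-2-(4-hydroxyphenyl)chroman-8-yl]chroman-2-yl]phenyl acetate F5, with C6-linked and 2,4-cis isomers removed on Sephadex LH-20. Methanolysis of the acetate (K2CO3, MeOH, 0 °C, argon) should give the phenol (2R,3R)-8-[(2S,4R)-7-(benzyloxy)-2-(4-hydroxyphenyl)chroman-4-yl]-2-(4-hydroxyphenyl)chroman-3,5,7-triol F6. Hydrogenolysis (H2, Pd(OH)2/C, THF/MeOH) rejoins the route at 13.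

**Further compounds**

F1 | step 5 | (3S)-3-(4-acetoxyphenyl)-3-[3-(benzyloxy)phenoxy]propanoic acid | OC(=O)C[C@H](Oc1cccc(OCc2ccccc2)c1)c1ccc(OC(C)=O)cc1
F2 | step 5 | 4-[(2S)-7-(benzyloxy)-4-oxochroman-2-yl]phenyl acetate | CC(=O)Oc1ccc([C@@H]2CC(=O)c3ccc(OCc4ccccc4)cc3O2)cc1
F3 | step 3 | 4-[(1S)-1-[3-(benzyloxy)phenoxy]-3,3-dimethoxypropyl]phenyl acetate | COC(OC)C[C@H](Oc1cccc(OCc2ccccc2)c1)c1ccc(OC(C)=O)cc1
F4 | step 3 | 4-[(2S)-7-(benzyloxy)-4-methoxychroman-2-yl]phenyl acetate | CC(=O)Oc1ccc([C@@H]2CC(OC)c3ccc(OCc4ccccc4)cc3O2)cc1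
F5 | step 4 | 4-[(2S,4R)-7-(benzyloxy)-4-[(2R,3R)-3,5,7-trihydroxy-2-(4-hydroxyphenyl)chroman-8-yl]chroman-2-yl]phenyl acetate | CC(=O)Oc1ccc([C@@H]2C[C@@H](c3c(O)cc(O)c4c3O[C@H](c3ccc(O)cc3)[C@H](O)C4)c3ccc(OCc5ccccc5)cc3O2)cc1
F6 | step 4 | (2R,3R)-8-[(2S,4R)-7-(benzyloxy)-2-(4-hydroxyphenyl)chroman-4-yl]-2-(4-hydroxyphenyl)chroman-3,5,7-triol | Oc1ccc([C@@H]2C[C@@H](c3c(O)cc(O)c4c3O[C@H](c3ccc(O)cc3)[C@H](O)C4)c3ccc(OCc5ccccc5)cc3O2)cc1
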